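**Plan**

- Retrosynthesis: the C8 angelate, the C3 acetate and the C11=C13 methylene come off last, and the cis-lactone is opened at C6–O to a tert-butyl ester. The Z-C4=C5 bond of the ten-membered carbocycle C1–C10 is then cut to an eleven-membered cyclic sulfone with SO2 between C4 and C5.
- What makes this possible: C4 and C5 each keep one α-hydrogen, their neighbours C3 and C6 carry only silyl ethers (poor nucleofuges), and a medium ring is expected to give the Z-trisubstituted olefin on SO2 loss.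
- Earlier cuts: both C–S bonds (Na2S on the C4 and C5 chlorides), C5–C6 (chloromethyl carbenoid on a Weinreb amide), C7–C8 (Evans aldol), C2–C3 (alkenylzinc + (S)-2-chloropropanal).
- Forward order: C15–C8 chain → full acyclic chain → thiacycle (step 15) → sulfone → 1(2)E,4Z-cyclodecadiene (step 17) → cis-γ-lactone (step 18) → methylene, acetate, angelate.
- Stereochemistry: C10 from Sharpless epoxidation; C3 from Cornforth–Felkin addition (C4 is a relay centre, erased in step 17); C7/C8 from the Evans syn-aldol; C6 from CBS reduction; E-C1=C2 from syn-hydrozirconation; Z-C4=C5 from the cis-fused episulfone.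

Key step: step 17

Remark: locants C1–C15 in the names are those of the germacrane skeleton of the target (C11, C12, C13 = lactone α-carbon, carbonyl, exocyclic CH2; C14, C15 = methyls on C10, C4).

Step 1
Reactants: 1 4-tert-butoxy-4-oxobutanoic acid; 2 (S)-4-benzyl-1,3-oxazolidin-2-one
Product: 4 tert-butyl 4-[(4S)-4-benzyl-2-oxo-1,3-oxazolidin-3-yl]-4-oxobutanoate, via mixed pivalic anhydride 3 (not isolated)
Conditions: PivCl, Et3N, THF, −20 °C; then 2, LiCl, −20 → 20 °C
Reagents that add atoms: none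
Why: N-acylation of the oxazolidinone by the in situ mixed anhydride (standard auxiliary loading), the hindered pivaloyl carbonyl not being attacked.

Step 2
Reactants: 5 methyl (S)-2-chloropropanoate
Product: 6 (S)-2-chloropropanal
Conditions: DIBAL-H (1.05 equiv), CH2Cl2, −78 °C; Rochelle salt; dried solution used at once
Reagents that add atoms: none
Why: Low-temperature DIBAL half-reduction of the ester through a stable tetrahedral aluminate should give the α-chloro aldehyde, which is used without storage to avoid epimerisation.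

Step 3
Reactants: 7 (E)-3-methylpent-2-en-4-yn-1-ol
Product: 8 [(2S,3S)-3-ethynyl-3-methyloxiran-2-yl]methanol
Conditions: Ti(Oi-Pr)4 (cat.), L-(+)-diisopropyl tartrate (cat.), t-BuOOH, 4 Å MS, CH2Cl2, −20 °C
Reagents that add atoms: tert-butyl hydroperoxide CC(C)(C)OO
Why: Sharpless asymmetric epoxidation of an E-trisubstituted allylic alcohol, where L-tartrate should give the (2S,3S)-epoxide (same sense as geraniol) and so fix the future C10.

Step 4
Reactants: 8 [(2S,3S)-3-ethynyl-3-methyloxiran-2-yl]methanol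
Product: 9 (R)-3-methylpent-4-yne-1,3-diol
Conditions: Red-Al, THF, −20 → 0 °C
Reagents that add atoms: none
Why: Hydroxyl-directed Red-Al opening of a 2,3-epoxy alcohol delivers hydride to C2 and leaves the quaternary C–O bond untouched, so the tertiary carbinol keeps the epoxide configuration.

Step 5
Reactants: 9 (R)-3-methylpent-4-yne-1,3-diol
Product: 10 (R)-3-methyl-3,5-bis(triethylsilyloxy)pent-1-yne
Conditions: TESOTf (2.4 equiv), 2,6-lutidine, CH2Cl2, −78 → 0 °C
Reagents that add atoms: triethylsilyl trifluoromethanesulfonate CC[Si](CC)(CC)OS(=O)(=O)C(F)(F)F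
Why: The silyl triflate silylates both the primary and the hindered tertiary propargylic hydroxyl.

Step 6
Reactants: 10 (R)-3-methyl-3,5-bis(triethylsilyloxy)pent-1-yne; 6 (S)-2-chloropropanal
Product: 13 (2S,3R,4E,6R)-2-chloro-6-methyl-6,8-bis(triethylsilyloxy)oct-4-en-3-ol, via alkenylzirconocene chloride 11 (not isolated), via alkenyl(methyl)zinc 12 (not isolated)
Conditions: Cp2Zr(H)Cl, CH2Cl2, 20 °C; Me2Zn, toluene, −65 °C; then 6, −65 → 0 °C
Reagents that add atoms: none
Why: syn-Hydrozirconation of the terminal alkyne fixes the E olefin, and after Zr→Zn transmetalation the base-free alkenylzinc should add to the α-chloro aldehyde under Cornforth–Felkin control (nucleophile anti to C–Cl) to give the anti-chlorohydrin, so C3 (R) follows from C4 (S).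

Step 7
Reactants: 13 (2S,3R,4E,6R)-2-chloro-6-methyl-6,8-bis(triethylsilyloxy)oct-4-en-3-ol
Product: 14 3-O-tert-butyldimethylsilyl ether of 13
Conditions: TBSOTf, 2,6-lutidine, CH2Cl2, −78 °C
Reagents that add atoms: tert-butyldimethylsilyl trifluoromethanesulfonate CC(C)(C)[Si](C)(C)OS(=O)(=O)C(F)(F)F
Why: Non-basic silylation protects the C3 hydroxyl before the chlorohydrin can close to an epoxide.

Step 8
Reactants: 14 3-O-tert-butyldimethylsilyl ether of 13
Product: 15 (3R,4E,6R,7S)-6-(tert-butyldimethylsilyloxy)-7-chloro-3-methyl-3-(triethylsilyloxy)oct-4-enal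
Conditions: (COCl)2, DMSO, CH2Cl2, −78 → −30 °C; then Et3N, −78 → 0 °C
Reagents that add atoms: none
Why: Under Swern conditions the unhindered primary TES ether is cleaved and oxidised directly to the aldehyde (a known selective oxidative deprotection), while the tertiary TES and secondary TBS ethers stay.

Step 9
Reactants: 4 tert-butyl 4-[(4S)-4-benzyl-2-oxo-1,3-oxazolidin-3-yl]-4-oxobutanoate; 15 (3R,4E,6R,7S)-6-(tert-butyldimethylsilyloxy)-7-chloro-3-methyl-3-(triethylsilyloxy)oct-4-enal
Product: 17 syn-aldol imide (3R,4S,7S,8R,10R; C6 N-acyloxazolidinone, C8-OH, C12 tert-butyl ester), via boron enolate 16 (not isolated)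
Conditions: n-Bu2BOTf, i-Pr2NEt, CH2Cl2, −78 → 0 °C; then 15, −78 → 0 °C; pH 7 buffer, MeOH, H2O2
Reagents that add atoms: none
Why: Evans syn-aldol, in which the Z-boron enolate of the imide reacts through a closed chair transition state on the face away from the benzyl group and should set C7 (S) and C8 (R) under auxiliary control.

Step 10
Reactants: 17 syn-aldol imide
Product: 18 C6 Weinreb amide (3R,4S,7S,8R,10R; C8-OH)
Conditions: MeNH(OMe)·HCl, AlMe3, THF, −20 → 0 °C
Reagents that add atoms: N,O-dimethylhydroxylamine hydrochloride CNOC.Cl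
Why: Aluminium amide transamination of a β-hydroxy imide, assisted by the free C8 hydroxyl, releases the auxiliary while the hindered tert-butyl ester does not react.

Step 11
Reactants: 18 C6 Weinreb amide
Product: 19 8-O-triisopropylsilyl Weinreb amide
Conditions: TIPSOTf, 2,6-lutidine, CH2Cl2, −78 → 0 °C
Reagents that add atoms: triisopropylsilyl trifluoromethanesulfonate CC(C)[Si](OS(=O)(=O)C(F)(F)F)(C(C)C)C(C)C
Why: The C8 hydroxyl is blocked with the most fluoride-resistant silyl group so that only the C6 oxygen can later lactonise.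

Step 12
Reactants: 19 8-O-triisopropylsilyl Weinreb amide
Product: 20 chloromethyl ketone (C5-Cl, C6 ketone; 3R,4S,7S,8R,10R)
Conditions: ICH2Cl, MeLi·LiBr, THF–Et2O, −78 °C
Reagents that add atoms: chloroiodomethane ClCI
Why: Chloromethyllithium formed by I/Li exchange adds once to the Weinreb amide (chelated tetrahedral intermediate) to give the α-chloro ketone, the tert-butyl ester and the alkyl chloride being inert at −78 °C.

Step 13
Reactants: 20 chloromethyl ketone
Product: 21 (6S)-chlorohydrin (3R,4S,6S,7R,8R,10R)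
Conditions: (S)-2-methyl-CBS-oxazaborolidine (cat.), catecholborane, toluene, −78 → −40 °C
Reagents that add atoms: none
Why: CBS reduction, where the catalyst tells the branched C7 side (large) from CH2Cl (small) and should give the (6S)-carbinol, the same sense as the Felkin preference of C7 (matched case), with catecholborane sparing the olefin.

Step 14
Reactants: 21 (6S)-chlorohydrin
Product: 22 6-O-triethylsilyl chlorohydrin (3R,4S,6S,7S,8R,10R)
Conditions: TESOTf, 2,6-lutidine, CH2Cl2, −78 °C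
Reagents that add atoms: triethylsilyl trifluoromethanesulfonate CC[Si](CC)(CC)OS(=O)(=O)C(F)(F)F
Why: Silylation under non-basic conditions prevents epoxide closure and puts a poor leaving group on C6 for the ring contraction.

Step 15
Reactants: 22 6-O-triethylsilyl chlorohydrin
Product: 24 eleven-membered thiacycle (S between C4 and C5; 3R,4R,6S,7S,8R,10R), via sodium thiolate 23 (not isolated)
Conditions: Na2S·9H2O, NaI (cat.), DMF, high dilution (syringe pump), 50 °C
Reagents that add atoms: sodium sulfide [Na+].[Na+].[S-2]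
Why: Double S-alkylation, in which sulfide displaces the primary C5 chloride and the weakly basic thiolate should then close the ring by SN2 at C4 with inversion under high dilution.

Step 16
Reactants: 24 eleven-membered thiacycle
Product: 25 thiacycle S,S-dioxide
Conditions: m-CPBA (2.2 equiv), NaHCO3, CH2Cl2, −20 → 0 °C
Reagents that add atoms: 3-chloroperoxybenzoic acid OOC(=O)c1cccc(Cl)c1
Why: Oxidation at sulfur is much faster than epoxidation of the two hindered olefins, which are deactivated by allylic oxygen.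

Step 17
Reactants: 25 thiacycle S,S-dioxide
Product: 27 ten-membered 1(2)E,4Z-diene tert-butyl ester (3R,6R,7S,8R,10R; 3-OTBS, 6-OTES, 8-OTIPS, 10-OTES), via episulfone 26 (not isolated)
Conditions: CBr2F2, KOH/Al2O3, t-BuOH–CH2Cl2, 0 → 20 °C
Reagents that add atoms: none
Why: An α-sulfonyl carbanion is brominated by CBr2F2, a second deprotonation at the other α-carbon closes the thiirane 1,1-dioxide 26 by 1,3-displacement, and 26 loses SO2 with retention to give the C4=C5 olefin. The closest known reaction type is the Ramberg–Bäcklund ring contraction of cyclic sulfones with in situ halogenation, which tolerates β-alkoxy sulfones and has been used for strained medium-ring trisubstituted Z-olefins. The ten-membered carbocycle closes in the 3-exo-tet episulfone formation inside the eleven-membered ring (11 → bicyclo[8.1.0] → 10), so the entropic cost of the medium ring was paid in the easier S-alkylation. No new stereocentre is formed: the relay centre C4 is erased, and the Z geometry should follow from the cis-fused episulfone, since a trans fusion would force a second E olefin into the ten-membered ring. The step needs halogenation and 1,3-elimination to beat E1cB loss of the C3 and C6 oxygens, which the silyl ethers (poor nucleofuges, no acyloxy group) and the low temperature are meant to secure, and it needs the sulfone α-C–H to react before the hindered tert-butyl ester enolises.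

Step 18
Reactants: 27 ten-membered diene tert-butyl ester
Product: 29 3,10-diol 8-O-triisopropylsilyl cis-6,12-lactone (3R,6R,7R,8R,10R), via triol tert-butyl ester 28 (not isolated)
Conditions: TBAF, THF, 0 → 20 °C; NH4Cl
Reagents that add atoms: none
Why: Fluoride removes the TES and allylic TBS ethers faster than the hindered secondary TIPS ether, and the C6 alkoxide should close the γ-lactone on the tert-butyl ester (5-exo-trig) while C8 stays blocked, so no 8,12-lactone can form.

Step 19
Reactants: 29 3,10-diol 8-O-triisopropylsilyl lactone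
Product: 32 α-methylene lactone 3,10-diol 8-O-triisopropylsilyl ether, via Mannich base 30 (not isolated), via trimethylammonium iodide 31 (not isolated)
Conditions: LDA (3.3 equiv), THF, −78 °C; CH2=NMe2+ I−, −78 → 20 °C; MeI, MeOH; NaHCO3, CH2Cl2–H2O
Reagents that add atoms: N,N-dimethylmethyleneiminium iodide C=[N+](C)C.[I-]
Why: Standard α-methylenation, in which the trianion (two alkoxides and the lactone enolate) undergoes a Mannich reaction at C11 and N-methylation followed by base-induced elimination gives the exocyclic olefin.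

Step 20
Reactants: 32 α-methylene lactone 3,10-diol
Product: 33 3-acetate (8-OTIPS, 10-OH)
Conditions: Ac2O, pyridine, DMAP (cat.), CH2Cl2, 0 °C
Reagents that add atoms: acetic anhydride CC(=O)OC(C)=O
Why: The secondary allylic C3 hydroxyl is acetylated while the tertiary C10 hydroxyl is too hindered to react.

Step 21
Reactants: 33 3-acetate
Product: 34 3-acetate 8,10-diol
Conditions: HF·pyridine (excess), THF, 20 → 35 °C
Reagents that add atoms: none
Why: Buffered HF cleaves the secondary TIPS ether under mildly acidic conditions that leave the acetate and the α-methylene lactone intact and avoid base-induced translactonisation to C8.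

Step 22
Reactants: 34 3-acetate 8,10-diol; 35 angelic acid
Product: 37 target (3R,6R,7S,8R,10R)-3-acetoxy-8-angeloyloxy-10-hydroxy-germacra-1(2)E,4Z,11(13)-trien-6,12-olide, via mixed Yamaguchi anhydride 36 (not isolated)
Conditions: 35, 2,4,6-Cl3C6H2COCl, Et3N, toluene, 20 °C; then 34, toluene, 75 °C
Reagents that add atoms: none
Why: Mixed-anhydride acylation of the secondary C8 hydroxyl without DMAP is a known way to keep the Z geometry of the angelate, and the tertiary C10 hydroxyl does not react.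

**Compound list**

1 | 4-tert-butoxy-4-oxobutanoic acid | CC(C)(C)OC(=O)CCC(=O)O | starting material
2 | (S)-4-benzyl-1,3-oxazolidin-2-one | O=C1OC[C@H](Cc2ccccc2)N1 | starting material
3 | mixed pivalic anhydride of 1 | CC(C)(C)OC(=O)CCC(=O)OC(=O)C(C)(C)C | intermediate
4 | tert-butyl 4-[(4S)-4-benzyl-2-oxo-1,3-oxazolidin-3-yl]-4-oxobutanoate | CC(C)(C)OC(=O)CCC(=O)N1C(=O)OC[C@@H]1Cc1ccccc1 | intermediate
5 | methyl (S)-2-chloropropanoate | C[C@H](Cl)C(=O)OC | starting material
6 | (S)-2-chloropropanal | C[C@H](Cl)C=O | intermediate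
7 | (E)-3-methylpent-2-en-4-yn-1-ol | C#C/C(C)=C/CO | starting material
8 | [(2S,3S)-3-ethynyl-3-methyloxiran-2-yl]methanol | C#C[C@]1(C)O[C@H]1CO | intermediate
9 | (R)-3-methylpent-4-yne-1,3-diol | C#C[C@](C)(O)CCO | intermediate
10 | (R)-3-methyl-3,5-bis(triethylsilyloxy)pent-1-yne | C#C[C@](C)(O[Si](CC)(CC)CC)CCO[Si](CC)(CC)CC | intermediate
11 | chlorobis(cyclopentadienyl)[(1E,3R)-3-methyl-3,5-bis(triethylsilyloxy)pent-1-enyl]zirconium | CC[Si](CC)(CC)OCC[C@@](C)(O[Si](CC)(CC)CC)/C=C/[Zr](Cl)(C1C=CC=C1)C1C=CC=C1 | intermediate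
12 | methyl[(1E,3R)-3-methyl-3,5-bis(triethylsilyloxy)pent-1-enyl]zinc | CC[Si](CC)(CC)OCC[C@@](C)(O[Si](CC)(CC)CC)/C=C/[Zn]C | intermediate
13 | (2S,3R,4E,6R)-2-chloro-6-methyl-6,8-bis(triethylsilyloxy)oct-4-en-3-ol | C[C@H](Cl)[C@H](O)/C=C/[C@](C)(O[Si](CC)(CC)CC)CCO[Si](CC)(CC)CC | intermediate
14 | 3-O-tert-butyldimethylsilyl ether of 13 | C[C@H](Cl)[C@H](O[Si](C)(C)C(C)(C)C)/C=C/[C@](C)(O[Si](CC)(CC)CC)CCO[Si](CC)(CC)CC | intermediate
15 | (3R,4E,6R,7S)-6-(tert-butyldimethylsilyloxy)-7-chloro-3-methyl-3-(triethylsilyloxy)oct-4-enal | C[C@H](Cl)[C@H](O[Si](C)(C)C(C)(C)C)/C=C/[C@](C)(O[Si](CC)(CC)CC)CC=O | intermediate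
16 | di-n-butylboron (Z)-enolate of 4 | CCCCB(CCCC)O/C(N1C(=O)OC[C@@H]1Cc1ccccc1)=C\CC(=O)OC(C)(C)C | intermediate
17 | syn-aldol imide (3R,4S,7S,8R,10R): C6 N-acyloxazolidinone, C8-OH, C12 tert-butyl ester | C[C@H](Cl)[C@H](O[Si](C)(C)C(C)(C)C)/C=C/[C@](C)(O[Si](CC)(CC)CC)C[C@@H](O)[C@H](CC(=O)OC(C)(C)C)C(=O)N1C(=O)OC[C@@H]1Cc1ccccc1 | intermediate
18 | C6 Weinreb amide, C8-OH (3R,4S,7S,8R,10R) | C[C@H](Cl)[C@H](O[Si](C)(C)C(C)(C)C)/C=C/[C@](C)(O[Si](CC)(CC)CC)C[C@@H](O)[C@H](CC(=O)OC(C)(C)C)C(=O)N(C)OC | intermediate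
19 | 8-O-triisopropylsilyl Weinreb amide | C[C@H](Cl)[C@H](O[Si](C)(C)C(C)(C)C)/C=C/[C@](C)(O[Si](CC)(CC)CC)C[C@@H](O[Si](C(C)C)(C(C)C)C(C)C)[C@H](CC(=O)OC(C)(C)C)C(=O)N(C)OC | intermediate
20 | chloromethyl ketone (C5-Cl, C6=O) | C[C@H](Cl)[C@H](O[Si](C)(C)C(C)(C)C)/C=C/[C@](C)(O[Si](CC)(CC)CC)C[C@@H](O[Si](C(C)C)(C(C)C)C(C)C)[C@H](CC(=O)OC(C)(C)C)C(=O)CCl | intermediate
21 | (6S)-chlorohydrin (3R,4S,6S,7R,8R,10R) | C[C@H](Cl)[C@H](O[Si](C)(C)C(C)(C)C)/C=C/[C@](C)(O[Si](CC)(CC)CC)C[C@@H](O[Si](C(C)C)(C(C)C)C(C)C)[C@H](CC(=O)OC(C)(C)C)[C@H](O)CCl | intermediate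
22 | 6-O-triethylsilyl chlorohydrin (3R,4S,6S,7S,8R,10R) | C[C@H](Cl)[C@H](O[Si](C)(C)C(C)(C)C)/C=C/[C@](C)(O[Si](CC)(CC)CC)C[C@@H](O[Si](C(C)C)(C(C)C)C(C)C)[C@H](CC(=O)OC(C)(C)C)[C@H](O[Si](CC)(CC)CC)CCl | intermediate
23 | sodium C5-thiolate of 22 | C[C@H](Cl)[C@H](O[Si](C)(C)C(C)(C)C)/C=C/[C@](C)(O[Si](CC)(CC)CC)C[C@@H](O[Si](C(C)C)(C(C)C)C(C)C)[C@H](CC(=O)OC(C)(C)C)[C@H](O[Si](CC)(CC)CC)C[S-].[Na+] | intermediate
24 | eleven-membered thiacycle, S between C4 and C5 (3R,4R,6S,7S,8R,10R) | C[C@H]1SC[C@@H](O[Si](CC)(CC)CC)[C@@H](CC(=O)OC(C)(C)C)[C@H](O[Si](C(C)C)(C(C)C)C(C)C)C[C@@](C)(O[Si](CC)(CC)CC)/C=C/[C@H]1O[Si](C)(C)C(C)(C)C | intermediate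
25 | thiacycle S,S-dioxide | C[C@H]1S(=O)(=O)C[C@@H](O[Si](CC)(CC)CC)[C@@H](CC(=O)OC(C)(C)C)[C@H](O[Si](C(C)C)(C(C)C)C(C)C)C[C@@](C)(O[Si](CC)(CC)CC)/C=C/[C@H]1O[Si](C)(C)C(C)(C)C | intermediate
26 | cis-fused episulfone (C4–C5 thiirane 1,1-dioxide) | C[C@@]12S(=O)(=O)[C@@H]1[C@@H](O[Si](CC)(CC)CC)[C@@H](CC(=O)OC(C)(C)C)[C@H](O[Si](C(C)C)(C(C)C)C(C)C)C[C@@](C)(O[Si](CC)(CC)CC)/C=C/[C@H]2O[Si](C)(C)C(C)(C)C | intermediate
27 | ten-membered 1(2)E,4Z-diene tert-butyl ester (3R,6R,7S,8R,10R) | C/C1=C/[C@@H](O[Si](CC)(CC)CC)[C@@H](CC(=O)OC(C)(C)C)[C@H](O[Si](C(C)C)(C(C)C)C(C)C)C[C@@](C)(O[Si](CC)(CC)CC)/C=C/[C@H]1O[Si](C)(C)C(C)(C)C | intermediate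
28 | 3,6,10-triol tert-butyl ester (8-OTIPS) | C/C1=C/[C@@H](O)[C@@H](CC(=O)OC(C)(C)C)[C@H](O[Si](C(C)C)(C(C)C)C(C)C)C[C@@](C)(O)/C=C/[C@H]1O | intermediate
29 | 3,10-diol 8-O-triisopropylsilyl cis-6,12-lactone (3R,6R,7R,8R,10R) | C1C(=O)O[C@@H]2/C=C(/C)[C@H](O)/C=C/[C@](C)(O)C[C@@H](O[Si](C(C)C)(C(C)C)C(C)C)[C@H]12 | intermediate
30 | 11-(dimethylaminomethyl) lactone (Mannich base) | CN(C)C[C@H]1C(=O)O[C@@H]2/C=C(/C)[C@H](O)/C=C/[C@](C)(O)C[C@@H](O[Si](C(C)C)(C(C)C)C(C)C)[C@H]12 | intermediate
31 | trimethylammonium iodide of 30 | C[N+](C)(C)C[C@H]1C(=O)O[C@@H]2/C=C(/C)[C@H](O)/C=C/[C@](C)(O)C[C@@H](O[Si](C(C)C)(C(C)C)C(C)C)[C@H]12.[I-] | intermediate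
32 | α-methylene lactone 3,10-diol 8-O-triisopropylsilyl ether | C=C1C(=O)O[C@@H]2/C=C(/C)[C@H](O)/C=C/[C@](C)(O)C[C@@H](O[Si](C(C)C)(C(C)C)C(C)C)[C@H]12 | intermediate
33 | 3-acetate (8-OTIPS, 10-OH) | C=C1C(=O)O[C@@H]2/C=C(/C)[C@H](OC(C)=O)/C=C/[C@](C)(O)C[C@@H](O[Si](C(C)C)(C(C)C)C(C)C)[C@H]12 | intermediate
34 | 3-acetate 8,10-diol | C=C1C(=O)O[C@@H]2/C=C(/C)[C@H](OC(C)=O)/C=C/[C@](C)(O)C[C@@H](O)[C@H]12 | intermediate
35 | angelic acid, (Z)-2-methylbut-2-enoic acid | C/C=C(/C)C(=O)O | starting material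
36 | angelic 2,4,6-trichlorobenzoic anhydride | C/C=C(/C)C(=O)OC(=O)c1c(Cl)cc(Cl)cc1Cl | intermediate
37 | target CNP0181631.1 | C=C1C(=O)O[C@@H]2/C=C(/C)[C@H](OC(C)=O)/C=C/[C@](C)(O)C[C@@H](OC(=O)/C(C)=C\C)[C@H]12 | target

**Count and risks**

Total: 22 steps. Longest linear sequence: 20 steps (steps 3–22; steps 1 and 2 are one-step side branches).

Steps most likely to fail:

1. Step 17. The α-sulfonyl carbanions may lose silyloxide from C3 or C6 by E1cB, the excess halogen donor may brominate the tert-butyl ester enolate, or closure to the trans-fused episulfone may give the E olefin. Fallback: the halogen is put in before the base and at the sulfide oxidation level, so no electrophilic halogen is present when carbanions form. N-Chlorosuccinimide (CCl4, 0 °C) should chlorinate sulfide 24 next to sulfur at the more substituted C4 to give the α-chloro sulfide F1 (one C4 epimer drawn, both serve). m-CPBA (2.2 equiv, NaHCO3, −20 °C) then gives the α-chloro sulfone F2. KOt-Bu (THF, −78 → 0 °C) deprotonates C5 and closes a cis-fused episulfone, which rejoins the route at 27.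

2. Step 15. Intramolecular SN2 at the secondary, β-branched C4 chloride may be slow enough for intermolecular S-alkylation (oligomers) and E2 loss of HCl to take over. Fallback: the two C–S bonds are made in separate operations. Starting from 22, potassium thioacetate (DMF, 40 °C) displaces only the primary C5 chloride to give the thioacetate F3. Cs2CO3 in MeOH–DMF (slow addition, high dilution, NaI, 50 °C) then releases a caesium thiolate that ring-closes at C4 and returns to 24.

3. Step 6. Facial selectivity in the alkenylzinc addition may be poor (C3 epimers), or the α-chloro aldehyde may epimerise. Fallback: C3 is set by reagent control on a ketone. The alkenylzirconocene 11 (from 10) is acylated with (S)-2-chloropropanoyl chloride (CuI cat., THF, 0 °C) to the enone F4. CBS reduction with the (R)-oxazaborolidine and catecholborane (alkenyl as the large group) should then give 13.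

**Further compounds**

F1 | step 17 | 4-chloro thiacycle (α-chloro sulfide of 24) | C[C@]1(Cl)SC[C@@H](O[Si](CC)(CC)CC)[C@@H](CC(=O)OC(C)(C)C)[C@H](O[Si](C(C)C)(C(C)C)C(C)C)C[C@@](C)(O[Si](CC)(CC)CC)/C=C/[C@H]1O[Si](C)(C)C(C)(C)C
F2 | step 17 | 4-chloro thiacycle S,S-dioxide | C[C@]1(Cl)S(=O)(=O)C[C@@H](O[Si](CC)(CC)CC)[C@@H](CC(=O)OC(C)(C)C)[C@H](O[Si](C(C)C)(C(C)C)C(C)C)C[C@@](C)(O[Si](CC)(CC)CC)/C=C/[C@H]1O[Si](C)(C)C(C)(C)C
F3 | step 15 | C5 thioacetate of 22 | C[C@H](Cl)[C@H](O[Si](C)(C)C(C)(C)C)/C=C/[C@](C)(O[Si](CC)(CC)CC)C[C@@H](O[Si](C(C)C)(C(C)C)C(C)C)[C@H](CC(=O)OC(C)(C)C)[C@H](O[Si](CC)(CC)CC)CSC(C)=O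
F4 | step 6 | (2S,4E,6R)-2-chloro-6-methyl-6,8-bis(triethylsilyloxy)oct-4-en-3-one | C[C@H](Cl)C(=O)/C=C/[C@](C)(O[Si](CC)(CC)CC)CCO[Si](CC)(CC)CC
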